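The constants were chosen freely.

Kilojoules per mole turn into powers of ten once we take logarithms, and the 21.0 kJ mol⁻¹ between the two capture steps is the figure we follow through the flasks: partner, dissolving from the held gas, takes each hand of substrate to the product of that hand, the two hands interconvert through the achiral form, and partner also passes into the dormant form.

the same everywhere: left-handed substrate 5.0 mM; gas 0.40 mM (held); right-handed substrate 5.0 mM; time 6.0 min
- dusk: temperature 75 °C
- autumn: temperature 50 °C
- dawn: temperature 25 °C
- noon: at 25 °C until 80 s, from then on at 75 °C

    partner + left-handed substrate → left-handed product (k1 = 68 L mol⁻¹ s⁻¹, Ea1 = 37.0 kJ mol⁻¹)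
    partner + right-handed substrate → right-handed product (k2 = 4.2 L mol⁻¹ s⁻¹, Ea2 = 58.0 kJ mol⁻¹)
    left-handed substrate ⇌ achiral form (K3 = 0.029, k3 = 1.5 s⁻¹, Ea3 = 64.0 kJ mol⁻¹, ΔH3 = 0 kJ mol⁻¹)
    right-handed substrate ⇌ achiral form (K3 = 0.029, k3 = 1.5 s⁻¹, Ea3 = 64.0 kJ mol⁻¹, ΔH3 = 0 kJ mol⁻¹)
    gas ⇌ partner, rate k5*(csat - [partner]) (k5 = 0.098 s⁻¹, csat = 0.40 mM)
    partner ⇌ dormant form (K6 = 88, k6 = 0.0088 s⁻¹, Ea6 = 74.0 kJ mol⁻¹, ΔH6 = −26.0 kJ mol⁻¹)
    (constants at 25 °C)

- partner is single-handed; left-handed substrate and right-handed substrate are mirror images of each other, charged as a racemate, each of them at the stated concentration
- at the start none of partner is dissolved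
- all constants are for 25 °C and move with temperature by the activation energies and enthalpies
- an excess is below zero if the other one leads
- the handed part of partner does not stay in what it makes, so the products of the two hands are mirror images too

- the flask that comes out highest in excess of left-handed product over right-handed product, or "all alike" when all lie within 1.5 percentage points (dusk / autumn / dawn / noon / all alike)
- excess of left-handed product over right-handed product at the end, dusk
- excess of left-handed product over right-handed product at the end, autumn
- excess of left-handed product over right-handed product at the end, dawn
- excess of left-handed product over right-handed product at the end, noon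

We reckon with the selectivity factor, the left-handed capture constant over the right-handed one. While the substrate stays racemic, the products form in that ratio, so the excess is the factor less one over the factor plus one, however much product has formed. At 25 °C the factor is 16.2, or 1.21 in powers of ten. Right-handed capture speeds up by 29 between the coldest and hottest flasks, and left-handed capture, with 37.0 kJ mol⁻¹ against 58.0 kJ mol⁻¹, gains a smaller power of the same step. The logarithm therefore loses 0.528, which leaves 4.80, the selectivity factor of the hot flask. Our excess is then 88.4% for dawn and 65.5% for dusk. Autumn we leave unreckoned, and for noon we expect a blend weighted by the product made before and after 80 s, a weighting we do not reckon here.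

Now we turn the question round. For dusk to stand above dawn, right-handed capture has to have the lower activation energy, and here it has 21.0 kJ mol⁻¹ more. For "all alike" the excess has to stay within 1.5 percentage points from dawn to dusk, and ours falls by 23 points. The rule itself asks that the substrate stay racemic. Even with [partner] at 0.40 mM, left-handed substrate is captured at 0.0272 s⁻¹ at 25 °C and leaves for the achiral form at 1.5 s⁻¹, which is faster by 1.74 powers of ten. That passage carries 27.0 kJ mol⁻¹ more activation energy than left-handed capture, so at 75 °C the margin is 2.42, and the margin at 25 °C is the smaller of the two.

The forecast names dawn, with 65.5% for dusk, 78.6% for autumn, 88.3% for dawn and 70.9% for noon, on the ground that "Interconversion of the substrate hands through the achiral form is far faster than capture by partner". For autumn and noon it goes beyond our reckoning.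

The flask gives 65.5% for dusk, 78.7% for autumn, 88.3% for dawn and 70.7% for noon, so dawn stands highest, and the dusk value lies beside our 65.5%. We use the hot factor 4.80 on the neighbour, the noon flask read at 1.5 min. At the change, 1.33 min, noon holds 21.3% left-handed and 1.32% right-handed product, in percent of the two substrates together charged, and at the reading the two products together reach 26.6%. So 4.01% came after the change, and split as 4.80 to one it brings right-handed product to 2.01%, against 2.01% in the flask. That gives an excess of 84.9%, and the flask reads 84.9%.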